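The numbers in the tables were computed from invented constants.

Does more reagent always buy more triple product at a fixed time, or can a flask overshoot?

| setting | delta | gamma | Monday's | Thursday's | Friday's | Wednesday's | Tuesday's |
|---|---|---|---|---|---|---|---|
| starting material | 0.10 M | 0.10 M | 0.10 M | 0.10 M | 0.10 M | 0.10 M | 0.10 M |
| reagent | 0.056 M | 1.1 M | 0.100 M | 0.200 M | 0.400 M | 0.800 M | 1.50 M |
| remark | run made earlier | run made earlier |  |  |  |  |  |
| time |  |  | 2.5 h | 2.5 h | 2.5 h | 2.5 h | 2.5 h |

| run | time / h | triple product / % |
|---|---|---|
| delta | 0.417 | 5 |
| delta | 0.833 | 0 |
| delta | 1.33 | 0 |
| delta | 1.50 | 2 |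
| delta | 2.00 | 0 |
| delta | 2.50 | 0 |
| gamma | 0.200 | 2 |
| gamma | 0.333 | 5 |
| gamma | 0.500 | 11 |
| gamma | 0.833 | 28 |
| gamma | 1.50 | 51 |
| gamma | 2.50 | 49 |

(scatter of a reading: 2 percentage points)
- a reading or a percentage of triple product counts all its forms, free or not
- "hardly changes" means that all values lie within two and a half points (for a concentration: within two and a half percent of the largest)
1. amount of triple product at the end, in percent of the starting material charged for Monday's, Thursday's, Friday's, Wednesday's, Tuesday's, in this order
2. how that number moves from the first to the last of them (hardly changes / falls all the way / rises all the way / rises, then falls / falls, then rises)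

**What does gamma show at its end?** It climbs from 28 % at 0.833 h to 51 % at 1.50 h, then reads 49 % at 2.50 h. The scatter of a reading is 2 percentage points.

**So is that a plateau?** The readings can't say. But I do not expect gamma's steep climb to go flat at once, so my own reading is that these two points are the flanks of a top lying midway, near 2.00 h. That would mean a further addition of reagent consumes triple product.

**What follows if so?** Suppose each stage is lost by a step first order in reagent. Every rate then carries the factor c(reagent), so I replace time by the exposure x, the integral of c(reagent) dt, and the factor drops out. With equal constants k, stage n integrates to c(starting material at the start)·(kx)ⁿ·exp(−kx)/n!, which tops at kx = n. In such a chain, with its constants held, each top falls at a fixed exposure, whatever the charge of reagent.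

**But the reagent is consumed. Isn't that the weak spot?** Yes. I still write x = c(reagent)·t, the pseudo-first-order view, for gamma, where 3 equivalents would take a quarter of its charge; this is a rough approximation, and a poorer one for smaller charges.

**What do you carry forward?** The turning charge c*, gamma's exposure at its top divided by the asked time: 0.880 M.

**And your commitment?** Wednesday's 0.800 M is lower than c*, so it ends on the rising side. Tuesday's 1.50 M is higher than c*, so it ends past the top. I therefore expect the row to rise, then fall.

The forecast gave 1 %, 4 %, 14 %, 37 % and 60 %, so rises all the way, reading gamma as “a plateau, most likely a reversible last addition”. We part at Tuesday's flask, which I place below Wednesday's.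

The flasks give 1.14 %, 6.50 %, 26.6 %, 50.7 % and 37.3 %, so the row rises, then falls.

reagent + double product → triple product (k = 0.0440 M⁻¹ min⁻¹); starting material + reagent → mono adduct (k = 0.0350 M⁻¹ min⁻¹); reagent + triple product → tetra adduct (k = 0.0110 M⁻¹ min⁻¹); starting material + triple product ⇌ idle adduct, settled at all times (K = 310 M⁻¹); reagent + mono adduct → double product (k = 0.0400 M⁻¹ min⁻¹) It turns at 0.86 M of reagent. Carried to Tuesday's flask, c* puts the top at a time of 1.47 h, earlier than the end. Tuesday's flask holds 50.9 % of triple product at 1.25 h and 37.3 % at 2.50 h.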